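**Plan**

- Retrosynthesis: the two benzyl ethers on ring C are cut last. Next comes the bond between ring B C1 and the carbonyl carbon of the A–B ester, by a carbonylative coupling in which ring A arrives as its aryl formate and the formyl carbon becomes that carbonyl. Then the B–C ester C–O bond is cut, and finally the aryl–CO2Me bond of ring A.
- Forward: one bromophenol, 4-bromo-3-methoxy-5-methylphenol, is made from 2-bromo-3-methylanisole by sterically controlled C–H borylation/oxidation. It supplies ring A (methoxycarbonylation, then O-formylation) and ring B (acylation of its OH with dibenzyl-protected orsellinic acid). The chain is joined C to B, then (B–C) to A, then debenzylated.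
- Enabling feature: in ring B the carbon that must carry the carbonyl (C1, between C2–OMe and C6–CH3, para to the acyloxy oxygen) holds the only C–Br bond of the coupling partner. The ring A oxygen to be acylated is a phenol para to CO2Me, so its formate releases CO and a reactive phenoxide under a weak base. Both depside carbonyls are flanked by two ortho substituents and should resist acyl exchange.
- Stereochemistry: the target has no stereocentre and no configurationally stable axis, so it is achiral and the request for a single enantiomer needs no stereocontrol.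

Key step: step 7

**Route**

Step 1
Reactants: 1 2-bromo-1-methoxy-3-methylbenzene (2-bromo-3-methylanisole)
Product: 3 4-bromo-3-methoxy-5-methylphenol, via aryl pinacol boronate 2 (not isolated)
Conditions: [Ir(OMe)(cod)]2 (1.5 mol %), dtbpy (3 mol %), B2pin2 (1.0 equiv), THF, 80 °C; then Oxone, acetone/H2O, rt
Reagents that add atoms: bis(pinacolato)diboron, CC1(C)OB(OC1(C)C)B1OC(C)(C)C(C)(C)O1 (its boryl group stays only in 2); Oxone (potassium peroxymonosulfate), [K+].[O-]S(=O)(=O)OO (source of the phenol oxygen)
Why: Iridium-catalysed C–H borylation is sterically governed and should take the only ring C–H without an ortho substituent (C5, para to bromine), and the C–B bond is then oxidised in the same pot with retention of position (one-pot borylation/oxidation to a phenol).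

Step 2
Reactants: 3 4-bromo-3-methoxy-5-methylphenol
Product: 4 methyl 4-hydroxy-2-methoxy-6-methylbenzoate
Conditions: Pd(OAc)2 (3 mol %), Xantphos (6 mol %), CO (1 atm), NEt3, MeOH, 70 °C
Reagents that add atoms: carbon monoxide, [C-]#[O+]; methanol, CO
Why: Palladium-catalysed methoxycarbonylation of the aryl bromide should proceed by oxidative addition, CO insertion and methanolysis of the aroyl–palladium species, with the large excess of methanol outcompeting the free phenol as nucleophile.

Step 3
Reactants: 4 methyl 4-hydroxy-2-methoxy-6-methylbenzoate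
Product: 5 methyl 4-(formyloxy)-2-methoxy-6-methylbenzoate
Conditions: HCO2H, Ac2O, 60 °C; then 4, NaOAc (cat.), toluene, rt
Reagents that add atoms: formic acid, O=CO (delivered as acetic formic anhydride, CC(=O)OC=O, made in the flask from formic acid and acetic anhydride)
Why: The mixed anhydride should transfer its more electrophilic, unhindered formyl group to the phenol oxygen (O-formylation with acetic formic anhydride), the methyl ester and methyl ether being inert.

Step 4
Reactants: 6 methyl 2,4-dihydroxy-6-methylbenzoate (methyl orsellinate)
Product: 7 methyl 2,4-bis(benzyloxy)-6-methylbenzoate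
Conditions: BnBr (2.5 equiv), K2CO3, DMF, 70 °C
Reagents that add atoms: benzyl bromide, BrCc1ccccc1
Why: Double Williamson etherification, in which heating in DMF should also alkylate the 2-OH that is hydrogen-bonded to the ester carbonyl while the hindered methyl ester stays intact.

Step 5
Reactants: 7 methyl 2,4-bis(benzyloxy)-6-methylbenzoate
Product: 8 2,4-bis(benzyloxy)-6-methylbenzoic acid
Conditions: KOH, DMSO/H2O, 100 °C; then aq. HCl
Reagents that add atoms: potassium hydroxide, [K+].[OH-]
Why: Saponification of the di-ortho-substituted methyl benzoate should succeed with poorly solvated hydroxide in hot aqueous DMSO, conditions to which benzyl ethers are stable.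

Step 6
Reactants: 8 2,4-bis(benzyloxy)-6-methylbenzoic acid; 3 4-bromo-3-methoxy-5-methylphenol
Product: 10 4-bromo-3-methoxy-5-methylphenyl 2,4-bis(benzyloxy)-6-methylbenzoate, via mixed trifluoroacetic anhydride 9 (not isolated)
Conditions: TFAA, toluene, 0 °C to rt
Reagents that add atoms: trifluoroacetic anhydride, O=C(OC(=O)C(F)(F)F)C(F)(F)F (its atoms stay only in 9)
Why: Trifluoroacetic anhydride should convert the hindered acid into a mixed anhydride that acylates the phenol at oxygen (the classical depside esterification), the aryl bromide, methyl ether and benzyl ethers being inert.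

Step 7
Reactants: 10 4-bromo-3-methoxy-5-methylphenyl 2,4-bis(benzyloxy)-6-methylbenzoate; 5 methyl 4-(formyloxy)-2-methoxy-6-methylbenzoate
Product: 11 methyl 4-{[4-{[2,4-bis(benzyloxy)-6-methylbenzoyl]oxy}-2-methoxy-6-methylbenzoyl]oxy}-2-methoxy-6-methylbenzoate, via methyl 4-hydroxy-2-methoxy-6-methylbenzoate 4 (not isolated)
Conditions: Pd(OAc)2 (5 mol %), Xantphos (10 mol %), NEt3 (2 equiv), 5 (1.5 equiv), toluene, 100 °C, sealed tube
Reagents that add atoms: none
Why: Triethylamine should fragment formate 5 into carbon monoxide and the phenoxide of 4 (both kept in the sealed vessel); Pd(0)/Xantphos adds oxidatively to the only C–Br bond of 10, CO inserts to give the 4-acyloxy-2-methoxy-6-methylbenzoyl–palladium species, and attack of the ring A phenoxide with reductive elimination forges the ester, so that the formyl carbon of 5 ends bonded to ring B C1. The closest known reaction type is the palladium-catalysed aryloxycarbonylation of aryl bromides with aryl formates as a CO-free carbonyl source (carbonylative esterification). No ring is closed and no stereocentre is formed. The step needs site selectivity (carbonyl on the ring B carbon between C–OMe and C–CH3), which the position of bromine fixed in step 1 secures, and chemoselectivity for C–Br over the ester C–O bonds, the benzyl ethers and the existing depside linkage. Exchange of the B–C ester by the liberated phenoxide should be suppressed because both depside carbonyls are flanked by two ortho substituents and only a weak amine base is present. The para-methoxycarbonyl group of ring A makes its phenoxide a good leaving group from the formate and a competent partner for the hindered aroyl–palladium intermediate, while CO insertion relieves the strain of the di-ortho-substituted aryl–palladium bond.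

Step 8
Reactants: 11 methyl 4-{[4-{[2,4-bis(benzyloxy)-6-methylbenzoyl]oxy}-2-methoxy-6-methylbenzoyl]oxy}-2-methoxy-6-methylbenzoate
Product: 12 methyl 4-{[4-{[2,4-dihydroxy-6-methylbenzoyl]oxy}-2-methoxy-6-methylbenzoyl]oxy}-2-methoxy-6-methylbenzoate (target)
Conditions: H2 (1 atm), 10% Pd/C, EtOAc, rt
Reagents that add atoms: none
Why: Hydrogenolysis of the two benzyl aryl ethers over palladium on carbon should free both ring C phenols, while the aryl esters, the methyl ester and the methyl ethers are not reduced and no aryl halide remains.

**Compound list**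

1 | 2-bromo-1-methoxy-3-methylbenzene (2-bromo-3-methylanisole) | COc1cccc(C)c1Br | starting material
2 | 2-(4-bromo-3-methoxy-5-methylphenyl)-4,4,5,5-tetramethyl-1,3,2-dioxaborolane | COc1cc(B2OC(C)(C)C(C)(C)O2)cc(C)c1Br | intermediate
3 | 4-bromo-3-methoxy-5-methylphenol | COc1cc(O)cc(C)c1Br | intermediate
4 | methyl 4-hydroxy-2-methoxy-6-methylbenzoate | COC(=O)c1c(C)cc(O)cc1OC | intermediate
5 | methyl 4-(formyloxy)-2-methoxy-6-methylbenzoate | COC(=O)c1c(C)cc(OC=O)cc1OC | intermediate
6 | methyl 2,4-dihydroxy-6-methylbenzoate (methyl orsellinate) | COC(=O)c1c(C)cc(O)cc1O | starting material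
7 | methyl 2,4-bis(benzyloxy)-6-methylbenzoate | COC(=O)c1c(C)cc(OCc2ccccc2)cc1OCc1ccccc1 | intermediate
8 | 2,4-bis(benzyloxy)-6-methylbenzoic acid | OC(=O)c1c(C)cc(OCc2ccccc2)cc1OCc1ccccc1 | intermediate
9 | 2,4-bis(benzyloxy)-6-methylbenzoic trifluoroacetic anhydride | O=C(OC(=O)C(F)(F)F)c1c(C)cc(OCc2ccccc2)cc1OCc1ccccc1 | intermediate
10 | 4-bromo-3-methoxy-5-methylphenyl 2,4-bis(benzyloxy)-6-methylbenzoate | COc1cc(OC(=O)c2c(C)cc(OCc3ccccc3)cc2OCc2ccccc2)cc(C)c1Br | intermediate
11 | methyl 4-{[4-{[2,4-bis(benzyloxy)-6-methylbenzoyl]oxy}-2-methoxy-6-methylbenzoyl]oxy}-2-methoxy-6-methylbenzoate | COC(=O)c1c(C)cc(OC(=O)c2c(C)cc(OC(=O)c3c(C)cc(OCc4ccccc4)cc3OCc3ccccc3)cc2OC)cc1OC | intermediate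
12 | methyl 4-{[4-{[2,4-dihydroxy-6-methylbenzoyl]oxy}-2-methoxy-6-methylbenzoyl]oxy}-2-methoxy-6-methylbenzoate | COC(=O)c1c(C)cc(OC(=O)c2c(C)cc(OC(=O)c3c(C)cc(O)cc3O)cc2OC)cc1OC | target

**Step count and risks**

Total step count: 8. Longest linear sequence: 5 steps (steps 1, 2, 3, 7, 8, or equally steps 4, 5, 6, 7, 8).

Steps most likely to fail:

Step 7. Oxidative addition and CO insertion at the di-ortho-substituted, electron-rich C–Br bond may be slow, so that protodebromination or acyl exchange of the B–C ester by the liberated phenoxide overtakes the coupling. The fallback is the classical ester-forming assembly; it sets out from 3 and comes back to the route at 11. Benzylation of 3 (BnBr, K2CO3, DMF) should give 5-(benzyloxy)-2-bromo-1-methoxy-3-methylbenzene F1. Bromine–lithium exchange (n-BuLi, THF, −78 °C) should give [4-(benzyloxy)-2-methoxy-6-methylphenyl]lithium F2, which is carboxylated with CO2 and acidified to 4-(benzyloxy)-2-methoxy-6-methylbenzoic acid F3. Activation with TFAA in toluene should give 4-(benzyloxy)-2-methoxy-6-methylbenzoic trifluoroacetic anhydride F4, which acylates phenol 4 to methyl 4-{[4-(benzyloxy)-2-methoxy-6-methylbenzoyl]oxy}-2-methoxy-6-methylbenzoate F5. Hydrogenolysis (H2, Pd/C, EtOAc) should give methyl 4-[(4-hydroxy-2-methoxy-6-methylbenzoyl)oxy]-2-methoxy-6-methylbenzoate F6. Acylation of F6 with acid 8 (TFAA, toluene, through 9) should give 11.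

Step 2. Oxidative addition into the hindered bromide may be retarded by the electron-rich phenoxide form of the substrate, and the phenol may capture the aroyl–palladium species to give oligomeric aryl esters. The fallback sets out from 6 and comes back at 4. Selective benzylation of the non-chelated 4-OH of 6 (BnBr, 1.05 equiv, K2CO3, acetone, reflux) should give methyl 4-(benzyloxy)-2-hydroxy-6-methylbenzoate F7. Methylation of the chelated 2-OH (MeI, K2CO3, DMF, 60 °C) should give methyl 4-(benzyloxy)-2-methoxy-6-methylbenzoate F8. Hydrogenolysis (H2, Pd/C, EtOAc) should give 4.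

Step 3. The activated aryl formate may lose its formyl group by hydrolysis during isolation, or decarbonylate early through traces of base. The fallback sets out from 4 and comes back at 11. Formate 5 is left out, and 10 and 4 are coupled under carbon monoxide gas in a three-component aryloxycarbonylation (Pd(OAc)2, Xantphos, CO 1 atm, NEt3, toluene, 100 °C). This fallback makes no new compound (F0).

**Further compounds**

F1 | step 7 | 5-(benzyloxy)-2-bromo-1-methoxy-3-methylbenzene | COc1cc(OCc2ccccc2)cc(C)c1Br
F2 | step 7 | [4-(benzyloxy)-2-methoxy-6-methylphenyl]lithium | [Li]c1c(C)cc(OCc2ccccc2)cc1OC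
F3 | step 7 | 4-(benzyloxy)-2-methoxy-6-methylbenzoic acid | COc1cc(OCc2ccccc2)cc(C)c1C(=O)O
F4 | step 7 | 4-(benzyloxy)-2-methoxy-6-methylbenzoic trifluoroacetic anhydride | COc1cc(OCc2ccccc2)cc(C)c1C(=O)OC(=O)C(F)(F)F
F5 | step 7 | methyl 4-{[4-(benzyloxy)-2-methoxy-6-methylbenzoyl]oxy}-2-methoxy-6-methylbenzoate | COC(=O)c1c(C)cc(OC(=O)c2c(C)cc(OCc3ccccc3)cc2OC)cc1OC
F6 | step 7 | methyl 4-[(4-hydroxy-2-methoxy-6-methylbenzoyl)oxy]-2-methoxy-6-methylbenzoate | COC(=O)c1c(C)cc(OC(=O)c2c(C)cc(O)cc2OC)cc1OC
F7 | step 2 | methyl 4-(benzyloxy)-2-hydroxy-6-methylbenzoate | COC(=O)c1c(C)cc(OCc2ccccc2)cc1O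
F8 | step 2 | methyl 4-(benzyloxy)-2-methoxy-6-methylbenzoate | COC(=O)c1c(C)cc(OCc2ccccc2)cc1OC
F0 | step 3 | none | none
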